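## Retrosynthetic overview

1. Target ⇒ open an O7/C8-fused enol lactone and make the isobutenyl group by Wittig olefination of an aldehyde; ring A is already dearomatised at this stage.
2. The C6–CH2 bond, the C6 quaternary centre and the side-chain centre ⇒ one organocatalytic dearomatising conjugate addition/protonation of a 6-prenyl phenol lactone onto 5-methyl-2-methylidenehex-5-enal (the proposed new step).
3. Lactone ring C (benzylic centre) ⇒ NHC-catalysed annulation of the 6-prenyl chromanone with 3-phenylprop-2-ynal at C8/O7.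
4. Prenyl at C6 ⇒ C-alkylation; pyranone ring B (C2, C3) ⇒ cinchona-catalysed oxa-Michael closure of tigloylphloroglucinol, made from phloroglucinol (ring A) and tigloyl chloride.
5. Ring order: ring A bought, ring B closed first, temporary lactone ring C second, ring A dearomatised third, ring C opened last. The enal comes from 2-methylpenta-1,4-diene by hydroformylation and α-methylenation.

Assumption: the target is one tautomer of an enolised cyclic triketone and is written in the given form; the catalyst enantiomers named are the working choices, and the antipode is taken if a test run shows the opposite sense.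

Locants: chromanone numbering (O1, C2 to C8a) for bicyclic compounds; pyrano[2,3-f]chromene numbering (O1, C2, C3, C4, C4a, C5, C6, C6a, O7, C8, C9, C10, C10a, C10b) for the lactones, where O7/C8 is the lactone and C10 the benzylic carbon.

## Route

Step 1
Reactants: 1 phloroglucinol; 2 tigloyl chloride
Product: 3 (E)-2-methyl-1-(2,4,6-trihydroxyphenyl)but-2-en-1-one
Conditions: AlCl3 (3.0 equiv), PhNO2/CH2Cl2 (1:1), 0 °C to rt, 3 h; cold 1 M HCl quench
Reagents that add atoms: none
Why: Friedel–Crafts C-acylation of the threefold-symmetric triol gives a single mono-acyl product, and the twisted α-methyl enone does not cyclise before the cold acidic quench, so the open ketone can be isolated.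

Step 2
Reactants: 3 (E)-2-methyl-1-(2,4,6-trihydroxyphenyl)but-2-en-1-one
Product: 4 (2S,3R)-5,7-dihydroxy-2,3-dimethylchroman-4-one (cis)
Conditions: quinidine (10 mol%), PhCl/THF (9:1), 20 °C, 48 h
Reagents that add atoms: none
Why: Cinchona-catalysed intramolecular oxa-Michael addition: the quinuclidine nitrogen activates one of the two equivalent ortho hydroxyls, the chiral ion pair fixes the face of attack at the β-carbon (C2, S), and kinetic protonation of the enol by the quinuclidinium gives the cis 3R methyl, so the first stereocentres come from an achiral ketone by asymmetric catalysis.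

Step 3
Reactants: 4 (2S,3R)-5,7-dihydroxy-2,3-dimethylchroman-4-one; 5 prenyl bromide
Product: 6 (2S,3R)-5,7-dihydroxy-2,3-dimethyl-6-(3-methylbut-2-en-1-yl)chroman-4-one
Conditions: 5 (1.0 equiv), KOH (2.2 equiv), H2O, 0 °C, 2 h; then 1 M HCl
Reagents that add atoms: none
Why: Alkaline C-alkylation of the 5,7-dioxido dianion in water favours C6, the carbon flanked by both oxido groups, and the dianion resists deprotonation at C3, so the cis ring should survive; the 8-prenyl and diprenyl by-products are removed by chromatography.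

Step 4
Reactants: 6 (2S,3R)-5,7-dihydroxy-2,3-dimethyl-6-(3-methylbut-2-en-1-yl)chroman-4-one; 7 3-phenylprop-2-ynal
Product: 8 (2S,3R,10R)-5-hydroxy-2,3-dimethyl-6-(3-methylbut-2-en-1-yl)-10-phenyl-2,3,9,10-tetrahydro-4H,8H-pyrano[2,3-f]chromene-4,8-dione
Conditions: 7 (1.3 equiv), (5aR,10bS)-5a,10b-dihydro-2-(2,4,6-trimethylphenyl)-4H,6H-indeno[2,1-b]-1,2,4-triazolo[4,3-d]-1,4-oxazinium chloride (10 mol%), i-Pr2NEt (10 mol%), toluene, 40 °C, 24 h
Reagents that add atoms: none
Why: NHC-catalysed redox annulation: the carbene turns the ynal into an α,β-unsaturated acyl azolium, which is attacked by C8 (the only free ring carbon) and then acylates O7 (the only free neighbouring oxygen) to close the dihydrocoumarin ring, with the aminoindanol backbone setting C10 (R) under catalyst control.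

Step 5
Reactants: 9 2-methylpenta-1,4-diene
Product: 10 5-methylhex-5-enal
Conditions: Rh(acac)(CO)2 (0.5 mol%), 4,5-bis(diphenylphosphino)-9,9-dimethylxanthene (1 mol%), CO/H2 (1:1, 10 bar), toluene, 60 °C
Reagents that add atoms: carbon monoxide, [C-]#[O+]
Why: Linear-selective hydroformylation with a wide-bite-angle diphosphine puts the formyl group on the terminal carbon of the monosubstituted alkene, while the 1,1-disubstituted alkene stays untouched.

Step 6
Reactants: 10 5-methylhex-5-enal
Product: 11 5-methyl-2-methylidenehex-5-enal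
Conditions: 37% aq. CH2O (1.1 equiv), pyrrolidine (10 mol%), propionic acid (10 mol%), i-PrOH, 45 °C, 2 h
Reagents that add atoms: formaldehyde, C=O
Why: Amine-catalysed α-methylenation (Mannich condensation of the enamine with formaldehyde, then loss of the amine) is reliable for linear aldehydes; the enal is used fresh.

Step 7
Reactants: 8 (2S,3R,10R)-5-hydroxy-2,3-dimethyl-6-(3-methylbut-2-en-1-yl)-10-phenyl-2,3,9,10-tetrahydro-4H,8H-pyrano[2,3-f]chromene-4,8-dione; 11 5-methyl-2-methylidenehex-5-enal
Product: 12 (2R)-2-{[(2S,3R,6R,10R)-2,3-dimethyl-6-(3-methylbut-2-en-1-yl)-4,5,8-trioxo-10-phenyl-2,3,4,5,9,10-hexahydro-6H,8H-pyrano[2,3-f]chromen-6-yl]methyl}-5-methylhex-5-enal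
Conditions: 11 (1.5 equiv), N1,N1-diethyl-3,3-dimethylbutane-1,2-diamine (20 mol%, the enantiomer that gives the R side-chain centre), 3,3'-bis(2,4,6-triisopropylphenyl)-1,1'-binaphthyl-2,2'-diyl hydrogen phosphate (20 mol%, enantiomer as required for the 6R centre), CHCl3, 0 °C, 24 to 48 h; short silica plug, used at once
Reagents that add atoms: none
Why: Proposed new method: a dearomatising conjugate addition with enantioselective protonation under primary-amine/chiral-phosphate catalysis, in which the primary amine forms an iminium ion with the α-branched enal 11, the phosphate anion holds the C5–OH of 8 by a hydrogen bond and so selects the face of the prenyl-bearing C6 (ortho to that hydroxyl, para to O1, the only nucleophilic ring carbon outside the lactone) that attacks the iminium CH2, C6 cannot re-aromatise because it carries no hydrogen so the push-pull dienone is kept, and the enamine is then protonated by the neighbouring tertiary ammonium N–H of the diamine to set the side-chain centre; the two centres form in separate elementary steps, each governed by a different chiral component, so the (6R),(2R) pair is reached by choosing each enantiomer independently; the closest known reaction types are primary-amine-catalysed Friedel–Crafts alkylation with enantioselective enamine protonation of α-substituted acroleins, organocatalytic dearomatisation of 1-substituted 2-naphthols with Michael acceptors, and alkylative dearomatisation of acylphloroglucinols with enals.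

Step 8
Reactants: 12 (2R)-2-{[(2S,3R,6R,10R)-2,3-dimethyl-6-(3-methylbut-2-en-1-yl)-4,5,8-trioxo-10-phenyl-2,3,4,5,9,10-hexahydro-6H,8H-pyrano[2,3-f]chromen-6-yl]methyl}-5-methylhex-5-enal
Product: 14 (3R)-3-{(2S,3R,6S)-4-hydroxy-2,3-dimethyl-6-[(2R)-5-methyl-2-(2-methylprop-1-en-1-yl)hex-5-en-1-yl]-6-(3-methylbut-2-en-1-yl)-5,7-dioxo-3,5,6,7-tetrahydro-2H-chromen-8-yl}-3-phenylpropanoic acid (the target), via enol lactone 13 (not isolated)
Conditions: i-PrPPh3I (1.3 equiv), n-BuLi (1.25 equiv), THF, 0 °C; then 12, −78 °C, 30 min; then LiOH (3 equiv), THF/H2O (3:1), 0 °C, 30 min; 1 M HCl to pH 3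
Reagents that add atoms: isopropyltriphenylphosphonium iodide, CC(C)[P+](c1ccccc1)(c1ccccc1)c1ccccc1.[I-]; lithium hydroxide, [Li+].[OH-]
Why: Wittig olefination with the non-stabilised isopropylidene ylide is fast on the aldehyde at −78 °C and should leave the α-centre, C3 and the hindered ring carbonyls alone, after which hydroxide cleaves the activated enol lactone within minutes to the carboxylate and the enolised triketone, which is stable to base and gives the target on acidification.

## Compound list

1 | phloroglucinol (benzene-1,3,5-triol) | Oc1cc(O)cc(O)c1 | starting material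
2 | tigloyl chloride, (E)-2-methylbut-2-enoyl chloride | C/C=C(\C)C(Cl)=O | starting material
3 | (E)-2-methyl-1-(2,4,6-trihydroxyphenyl)but-2-en-1-one | C/C=C(\C)C(=O)c1c(O)cc(O)cc1O | intermediate
4 | (2S,3R)-5,7-dihydroxy-2,3-dimethylchroman-4-one (cis) | O=C1[C@H](C)[C@H](C)Oc2cc(O)cc(O)c21 | intermediate
5 | prenyl bromide (1-bromo-3-methylbut-2-ene) | CC(C)=CCBr | starting material
6 | (2S,3R)-5,7-dihydroxy-2,3-dimethyl-6-(3-methylbut-2-en-1-yl)chroman-4-one | O=C1[C@H](C)[C@H](C)Oc2cc(O)c(CC=C(C)C)c(O)c21 | intermediate
7 | 3-phenylprop-2-ynal | O=CC#Cc1ccccc1 | starting material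
8 | (2S,3R,10R)-5-hydroxy-2,3-dimethyl-6-(3-methylbut-2-en-1-yl)-10-phenyl-2,3,9,10-tetrahydro-4H,8H-pyrano[2,3-f]chromene-4,8-dione | O=C1[C@H](C)[C@H](C)Oc2c3c(c(CC=C(C)C)c(O)c21)OC(=O)C[C@@H]3c1ccccc1 | intermediate
9 | 2-methylpenta-1,4-diene | C=CCC(C)=C | starting material
10 | 5-methylhex-5-enal | C=C(C)CCCC=O | intermediate
11 | 5-methyl-2-methylidenehex-5-enal | C=C(C)CCC(=C)C=O | intermediate
12 | (2R)-2-{[(2S,3R,6R,10R)-2,3-dimethyl-6-(3-methylbut-2-en-1-yl)-4,5,8-trioxo-10-phenyl-2,3,4,5,9,10-hexahydro-6H,8H-pyrano[2,3-f]chromen-6-yl]methyl}-5-methylhex-5-enal | C=C(C)CC[C@@H](C=O)C[C@@]1(CC=C(C)C)C(=O)C2=C(O[C@@H](C)[C@@H](C)C2=O)C2=C1OC(=O)C[C@@H]2c1ccccc1 | intermediate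
13 | (2S,3R,6S,10R)-2,3-dimethyl-6-[(2R)-5-methyl-2-(2-methylprop-1-en-1-yl)hex-5-en-1-yl]-6-(3-methylbut-2-en-1-yl)-10-phenyl-2,3,9,10-tetrahydro-4H,8H-pyrano[2,3-f]chromene-4,5,8(6H)-trione (enol lactone of the target) | C=C(C)CC[C@@H](C=C(C)C)C[C@@]1(CC=C(C)C)C(=O)C2=C(O[C@@H](C)[C@@H](C)C2=O)C2=C1OC(=O)C[C@@H]2c1ccccc1 | intermediate
14 | (3R)-3-{(2S,3R,6S)-4-hydroxy-2,3-dimethyl-6-[(2R)-5-methyl-2-(2-methylprop-1-en-1-yl)hex-5-en-1-yl]-6-(3-methylbut-2-en-1-yl)-5,7-dioxo-3,5,6,7-tetrahydro-2H-chromen-8-yl}-3-phenylpropanoic acid | C=C(C)CC[C@@H](C=C(C)C)C[C@@]1(CC=C(C)C)C(=O)C2=C(O)[C@H](C)[C@H](C)OC2=C([C@H](CC(=O)O)c2ccccc2)C1=O | target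

## Step count and risks

Total: 8 steps. Longest linear sequence: 6 steps (1, 2, 3, 4, 7, 8); steps 5 and 6 form the side branch that joins at step 7.

The three steps most likely to fail:

**Step 3 (C6 versus C8 prenylation, and base contact of the cis-chromanone).** The fallback prenylates before ring B is closed. It sets out from 3: Pd(PPh3)4 (5 mol%) and prenyl methyl carbonate in THF at rt (neutral Tsuji–Trost C-allylation; the two free ring carbons of 3 are equivalent, so only one mono-C-prenyl isomer is possible) give (E)-2-methyl-1-[2,4,6-trihydroxy-3-(3-methylbut-2-en-1-yl)phenyl]but-2-en-1-one F1. The quinidine-catalysed oxa-Michael closure of step 2 is then run on this ketone; it should close through the less hindered hydroxyl remote from the prenyl group, the preference known for 3'-prenylated 2',4',6'-trihydroxychalcones closing to 6-prenylflavanones. The fallback comes back to the route at 6.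

**Step 7 (the new reaction).** Likely failure modes are low reactivity of the chelated phenol, reversibility, aminolysis of the aryl lactone by the catalyst, and poor control of either centre. The fallback splits the two centres and uses known reactions only. It sets out from 8: base-mediated alkylative dearomatisation with acrolein (Cs2CO3, THF, −20 °C, the known conjugate-addition dearomatisation of C-substituted acylphloroglucinol-type phenols) gives the C6-quaternary aldehyde as two C6 epimers. These are diastereomers and are separated by preparative HPLC to give 3-[(2S,3R,6S,10R)-2,3-dimethyl-6-(3-methylbut-2-en-1-yl)-4,5,8-trioxo-10-phenyl-2,3,4,5,9,10-hexahydro-6H,8H-pyrano[2,3-f]chromen-6-yl]propanal F2. The established amine-catalysed Michael addition of this aldehyde to methyl vinyl ketone ((R)-2-[diphenyl(trimethylsilyloxy)methyl]pyrrolidine, 10 mol%, catechol co-catalyst, CHCl3, 4 °C; antipode if needed) sets the side-chain centre under catalyst control and gives (2R)-2-{[(2S,3R,6R,10R)-2,3-dimethyl-6-(3-methylbut-2-en-1-yl)-4,5,8-trioxo-10-phenyl-2,3,4,5,9,10-hexahydro-6H,8H-pyrano[2,3-f]chromen-6-yl]methyl}-5-oxohexanal F3. Two Wittig reactions in one flask (Ph3P=CMe2 at −78 °C on the aldehyde, then Ph3P=CH2 at 0 °C on the methyl ketone) bring the fallback back to the route at 13, which is opened with LiOH as in step 8.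

**Step 8 (a basic ylide on an α-branched aldehyde next to an enol lactone and an epimerisable C3).** The fallback reverses the order of the two operations. It sets out from 12: LiOH (THF/H2O, 0 °C, 15 min, then pH 4) opens the enol lactone first and gives (3R)-3-{(2S,3R,6R)-6-[(2R)-2-formyl-5-methylhex-5-en-1-yl]-4-hydroxy-2,3-dimethyl-6-(3-methylbut-2-en-1-yl)-5,7-dioxo-3,5,6,7-tetrahydro-2H-chromen-8-yl}-3-phenylpropanoic acid F4. In this compound ring A is an enolised triketone and the aldehyde can rest as a cyclic hemiacetal on the C7 enol oxygen. Wittig olefination of this lactol with excess Ph3P=CMe2 (4 equiv; the first two equivalents only deprotonate the acid and the triketone, which shields C3 and the ring carbonyls) comes back to the route at 14.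

Further compounds

F1 | step 3 | (E)-2-methyl-1-[2,4,6-trihydroxy-3-(3-methylbut-2-en-1-yl)phenyl]but-2-en-1-one | C/C=C(\C)C(=O)c1c(O)cc(O)c(CC=C(C)C)c1O
F2 | step 7 | 3-[(2S,3R,6S,10R)-2,3-dimethyl-6-(3-methylbut-2-en-1-yl)-4,5,8-trioxo-10-phenyl-2,3,4,5,9,10-hexahydro-6H,8H-pyrano[2,3-f]chromen-6-yl]propanal | O=CCC[C@@]1(CC=C(C)C)C(=O)C2=C(O[C@@H](C)[C@@H](C)C2=O)C2=C1OC(=O)C[C@@H]2c1ccccc1
F3 | step 7 | (2R)-2-{[(2S,3R,6R,10R)-2,3-dimethyl-6-(3-methylbut-2-en-1-yl)-4,5,8-trioxo-10-phenyl-2,3,4,5,9,10-hexahydro-6H,8H-pyrano[2,3-f]chromen-6-yl]methyl}-5-oxohexanal | CC(=O)CC[C@@H](C=O)C[C@@]1(CC=C(C)C)C(=O)C2=C(O[C@@H](C)[C@@H](C)C2=O)C2=C1OC(=O)C[C@@H]2c1ccccc1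
F4 | step 8 | (3R)-3-{(2S,3R,6R)-6-[(2R)-2-formyl-5-methylhex-5-en-1-yl]-4-hydroxy-2,3-dimethyl-6-(3-methylbut-2-en-1-yl)-5,7-dioxo-3,5,6,7-tetrahydro-2H-chromen-8-yl}-3-phenylpropanoic acid | C=C(C)CC[C@@H](C=O)C[C@@]1(CC=C(C)C)C(=O)C2=C(O)[C@H](C)[C@H](C)OC2=C([C@H](CC(=O)O)c2ccccc2)C1=O
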